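Remark: ring atoms are numbered C1 (carries the exocyclic C7H2O group), C2 (=CH) and C3 to C6, with On the oxygen on Cn, and open-chain intermediates keep these labels. Diol 1, the LiAlH4 reduction product of the acetonide of an L-tartrate diester, is taken as a purchased material, so the route needs no hydride reduction of its own.

## Structural features

The target is a single carbocycle, a cyclohex-1-ene in which C1 carries an exocyclic benzoyloxymethyl group (C7–O7Bz) and C2 is the vinylic CH. C3 to C6 are four contiguous oxygen-bearing stereocentres of configuration 3S,4R,5R,6R: O3/O4 trans, O4/O5 trans, O5/O6 cis. O5 is benzoylated, whereas O3, O4 and O6 are free, and O3 and O6 are allylic. The fragile elements are the two benzoates, which can shift to a neighbouring free hydroxyl under base (O5 to O4 or O6, O7 to O6), and the allylic C3–O and C6–O bonds, which ionise under strong acid. The skeleton is small, so the real difficulty is to set four adjacent stereocentres in the absolute sense and to tell five oxygens apart so that exactly O5 and O7 are acylated. The key step exploits the cis pair C5–O5/C6–O6 lying next to the trans pair C3–O3/C4–O4: the trans pair maps onto the two stereocentres of L-tartaric acid, and C5 and C6 can both be aldehyde carbons of an open chain that are joined reductively on samarium. For that, C1=C2 must be a Z enal, and because the two one-carbon arms on C1 (C6 and C7) differ only in what their oxygens carry, the alkene geometry decides which arm becomes ring carbon C6 and must not be scrambled by acyl transfer between the arms. In the closed ring the trans-fused isopropylidene ketal holds O3 and O4 equatorial, which makes O5 equatorial and O6 pseudoaxial and so distinguishes the two new hydroxyls for the last benzoylation.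

## Logic of the disconnections

16 ⇒ 15. The last forward operation breaks the two O–C bonds that tie O3 and O4 to the ketal carbon. Keeping these oxygens masked to the end means only O5 and O6 ever have to be told apart, and the ketal is the one bought with 1. The forward step may use mild acid only, because two benzoates and two allylic C–O bonds are present.

15 ⇒ 14 + 10. The O5–C(acyl) bond is cut. This leaves a cis diol and returns the second benzoate to a bulk reagent. Forward, the acylation must pick equatorial O5 over pseudoaxial, allylic O6 and must not set the O7 ester moving.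

14 ⇒ 13. The C5–C6 ring bond is cut so that both carbons become aldehyde carbons. The ring, one skeletal bond and two stereocentres disappear at once, and the open chain keeps only the stereocentres of 1. Forward, the reductive coupling must give the cis diol on the face away from O4, and the conjugated aldehyde must couple through C6 without being reduced further.

13 ⇒ 12. No skeletal bond is cut; C5 and C6 are each taken down one oxidation level. 13 is too sensitive to carry through protecting-group steps, so it is made last and used at once. The forward double oxidation must form both aldehydes together, without Z/E isomerisation, γ-deprotonation or lactol formation.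

12 ⇒ 11. The O5–CH2Ar and O6–CH2Ar bonds are restored. One arylmethyl group on both oxygens lets one operation free both, and it is chosen because it leaves under neutral oxidative conditions. In 12 a base-promoted 1,3-acyl shift from O7 to O6 would amount to inverting the alkene geometry, so the forward step must avoid basic reagents.

11 ⇒ 9 + 10. The O7–C(acyl) bond is cut. Putting this benzoate on early fixes which arm is C7 and removes a late selectivity problem. Forward it is a plain acylation of the only free hydroxyl.

9 ⇒ 8. The C7 alcohol is traced back to an ester (C7–OEt bond restored), because an ester is what an olefination delivers trans to C3. Forward, the reduction must be 1,2 and leave the alkene geometry alone.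

8 ⇒ 4 + 5 + 6 (through 7). The C1=C2 double bond and the O6–C6 bond are cut. This separates the chiral four-carbon piece (C2–C5) from an achiral three-carbon piece (C1, C6, C7) and a simple alcohol. Forward, the olefination must give the E ester, so that the ester arm (C7) is trans and the ether arm (C6) cis to C3, and 7 must add to 4 faster than it loses alkoxide.

4 ⇒ 3. C2 is taken down from aldehyde to alcohol; no bond is cut. Forward, the oxidation must not epimerise C3, which is helped by the trans-disubstituted dioxolane being the more stable arrangement.

3 ⇒ 1 + 2. The O5–CH2Ar bond is cut. The two hydroxyls of 1 are homotopic, so the only demand is mono- rather than bis-alkylation.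

## Other disconnections considered

Alternative 1: C1–C6 and C4–C5 are cut in a retro-Diels–Alder sense, after O3 has been moved back to C1 by an allylic 1,3-shift (alkene to C2=C3) and O4 tied to C7 as a lactone.
- Forward key step: endo cycloaddition of the cinchona-alkaloid-bound anion of 3-hydroxy-2H-pyran-2-one A1 to vinylene carbonate A2, giving the bridged lactone A3 with the carbocycle, the bridgehead C1–OH and the cis C5/C6 carbonate in place.
- In its favour: two achiral bulk compounds give the ring and four stereocentres (C1, C4, C5, C6) in one catalytic step. The cis C5/C6 relationship is inherited from the dienophile geometry, and endo addition puts O5/O6 anti to O4.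
- Against it here: A2 is not the electron-poor, hydrogen-bond-accepting kind of dienophile on which this anionic cycloaddition and its enantiocontrol depend. A3 can lose CO2 on warming. The tertiary C1–OH must then be transposed suprafacially to C3, and after opening of lactone and carbonate the hydroxyls must be sorted with no built-in distinction between O3, O4, O5 and O6.
- Comparison: structurally it reaches the carbocycle far sooner and secures the cis diol by geometry instead of chelation; on both points it is the better plan. Mechanistically a concerted cycloaddition is cleaner than a ketyl coupling, but its feasibility with this dienophile is the open question, whereas the pinacol closure has close analogy. In step economy the short start is likely to be used up by the transposition and the protecting-group work needed to benzoylate only O5 and O7, so it is expected to be about equal in length and less certain.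

Alternative 2: the cut is the C2–C3 bond, seen as an aldol bond, with C7 removed so that C1 is a ketone.
- Forward key step: a catalytic salt of divalent mercury in aqueous acetone would hydrate the exocyclic enol ether of methyl 3-O-benzoyl-2,4-bis-O-(tert-butyldimethylsilyl)-6-deoxy-α-D-arabino-hex-5-enopyranoside A4. The anomeric carbon is released as the C3 aldehyde and the C2 mercurio-enolate adds to it to give the cyclohexanone A5.
- In its favour: the carbocyclisation is a dependable polar process, and C4, C5 and C6 come from the sugar with fixed configuration. The O5 benzoate is carried from the start, so no regioselective acylation of a diol is needed; on this point it is the better plan.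
- Against it here: the sugar needs the altro arrangement of O2–O4, which is not that of a common hexose and must be built by inversions, plus three protecting-group placements and the 5,6-elimination. This carbocyclisation usually places the new hydroxyl trans to the oxygen two carbons away, whereas A5 has O3 and O5 cis, so the wanted C3 epimer may be the minor one. A5 is a β-hydroxy ketone prone to lose O3. C7 must still be attached at C1 with the alkene placed at C1=C2, which costs several more steps.
- Comparison: both plans take the absolute configuration from the chiral pool and are equal on that count. The ring closure is mechanistically more predictable than a samarium ketyl coupling, but the new stereocentre is less well controlled than C5/C6 in the chosen plan. In step economy the alternative is expected to be clearly longer, and it uses a toxic mercury salt.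

Alternative 3: no ring bond is cut. The six ring carbons and C7 come from an arene, and the cut is at C4–O and C5–O of an epoxide on the quinone monoketal (3,3-dimethoxy-6-oxocyclohexa-1,4-dien-1-yl)methyl benzoate A6.
- Forward key step: an alkyl hydroperoxide anion paired with a cinchona-derived ammonium phase-transfer catalyst would add to C4 of the C6(=O)–C5=C4 enone and close onto C5 to give the epoxy ketone A7. Reduction at C6, opening of the epoxide at C5 by benzoate with inversion, ketal hydrolysis and reduction at C3 would follow.
- In its favour: it is by far the shortest line, and all seven carbons and the O7 benzoate are present from the first intermediate. The two enone double bonds of A6 differ enough (C4=C5 unsubstituted, C1=C2 substituted) for site-selective epoxidation, and the trans O4/O5 relationship follows from epoxide opening. In step economy it is the better plan.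
- Against it here: the absolute configuration rests wholly on catalyst control over a flat, prochiral dienone, and the basic peroxide medium threatens the primary benzoate. Three later substrate-controlled events must each go the right way: hydride delivery at C6 trans to the future O5, benzoate attack at C5 and not C4, and hydride delivery at C3 cis to O4.
- Comparison: structurally it builds no C–C bond and is the more economical. Mechanistically its polar steps are individually simple, but the stereochemical risk is spread over four steps, whereas the chosen plan takes C3 and C4 from L-tartaric acid and sets C5 and C6 in one templated step. On security of absolute and relative configuration the chosen plan is judged the better.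

Key step: step 8

## Route

Step 1
Reactants: 1 (4S,5S)-2,3-O-isopropylidene-L-threitol [(4S,5S)-2,2-dimethyl-1,3-dioxolane-4,5-dimethanol]; 2 4-methoxybenzyl chloride
Product: 3 [(4S,5S)-5-{[(4-methoxybenzyl)oxy]methyl}-2,2-dimethyl-1,3-dioxolan-4-yl]methanol (mono-PMB ether; PMB = 4-methoxybenzyl)
Conditions: NaH (1.0 equiv), THF/DMF 4:1, 0 °C; then 2 (1.0 equiv), Bu4NI (5 mol%), 0 °C → rt
Reagents that add atoms: 4-methoxybenzyl chloride (2), COc1ccc(CCl)cc1
Why: Williamson ether synthesis on the monosodium alkoxide; the two hydroxyls of the C2-symmetric diol are homotopic, so only the degree of alkylation has to be controlled (one equivalent of base and halide), and no stereocentre is touched.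

Step 2
Reactants: 3 mono-PMB ether
Product: 4 (4R,5S)-5-{[(4-methoxybenzyl)oxy]methyl}-2,2-dimethyl-1,3-dioxolane-4-carbaldehyde (C2 aldehyde)
Conditions: (COCl)2, DMSO, CH2Cl2, −78 °C; then Et3N, −78 → 0 °C
Reagents that add atoms: none
Why: Swern oxidation of the primary alcohol; the C3 stereocentre α to the new aldehyde should hold because the trans-4,5-disubstituted dioxolane is the thermodynamically preferred arrangement and the base is added cold; 4 is used without chromatography.

Step 3
Reactants: 4 C2 aldehyde; 5 ethyl 2-(diethoxyphosphoryl)prop-2-enoate; 6 4-methoxybenzyl alcohol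
Product: 8 ethyl (2E)-2-{[(4-methoxybenzyl)oxy]methyl}-3-[(4S,5S)-5-{[(4-methoxybenzyl)oxy]methyl}-2,2-dimethyl-1,3-dioxolan-4-yl]prop-2-enoate, via sodium phosphonate carbanion 7 (not isolated)
Conditions: 6 (1.2 equiv), NaH (1.2 equiv), THF, 0 °C; 5 (1.2 equiv), −78 → 0 °C; then 4, −78 °C → rt
Reagents that add atoms: ethyl 2-(diethoxyphosphoryl)prop-2-enoate (5), C=C(C(=O)OCC)P(=O)(OCC)OCC; 4-methoxybenzyl alcohol (6), COc1ccc(CO)cc1
Why: Tandem oxa-Michael addition and Horner–Wadsworth–Emmons olefination: the alkoxide of 6 adds to the doubly activated alkene of 5 to give the stabilised carbanion 7, which condenses with 4; with a sodium counter-ion in THF and warming, this α-branched phosphonoacetate anion is expected to give mainly the E ester (C3 trans to CO2Et, cis to the CH2OPMB arm). That geometry is what later makes the ether arm ring carbon C6 and the ester arm C7; the stereocentres of 4 are carried over unchanged.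

Step 4
Reactants: 8 E ester
Product: 9 (2Z)-2-{[(4-methoxybenzyl)oxy]methyl}-3-[(4S,5S)-5-{[(4-methoxybenzyl)oxy]methyl}-2,2-dimethyl-1,3-dioxolan-4-yl]prop-2-en-1-ol
Conditions: iBu2AlH (2.5 equiv), CH2Cl2, −78 °C; aq. potassium sodium tartrate
Reagents that add atoms: none
Why: 1,2-Reduction of an α,β-unsaturated ester to the allylic alcohol with iBu2AlH at low temperature; ethers, ketal and alkene geometry are unaffected (the descriptor changes from E to Z only because the priorities of the two arms change).

Step 5
Reactants: 9 allylic alcohol; 10 benzoyl chloride
Product: 11 (2E)-2-{[(4-methoxybenzyl)oxy]methyl}-3-[(4S,5S)-5-{[(4-methoxybenzyl)oxy]methyl}-2,2-dimethyl-1,3-dioxolan-4-yl]prop-2-en-1-yl benzoate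
Conditions: 10 (1.2 equiv), pyridine (3 equiv), DMAP (5 mol%), CH2Cl2, 0 °C
Reagents that add atoms: benzoyl chloride (10), O=C(Cl)c1ccccc1
Why: Acylation of the only free hydroxyl with an acid chloride under nucleophilic catalysis; it fixes the arm trans to C3 as C7–OBz before the second arm is unmasked.

Step 6
Reactants: 11 bis-PMB benzoate
Product: 12 (2E)-2-(hydroxymethyl)-3-[(4S,5S)-5-(hydroxymethyl)-2,2-dimethyl-1,3-dioxolan-4-yl]prop-2-en-1-yl benzoate
Conditions: DDQ (2.6 equiv), CH2Cl2/aq. NaH2PO4–Na2HPO4 buffer (pH 7) 10:1, 0 °C → rt
Reagents that add atoms: none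
Why: Oxidative cleavage of both 4-methoxybenzyl ethers by DDQ (hydride abstraction, then hydrolysis of the oxocarbenium ions by water); the buffered, non-basic medium should keep the O7 benzoate from shifting to the new O6 hydroxyl, which would be equivalent to E/Z scrambling, and ketal and alkene are inert.

Step 7
Reactants: 12 diol
Product: 13 (2Z)-2-formyl-3-[(4S,5R)-5-formyl-2,2-dimethyl-1,3-dioxolan-4-yl]prop-2-en-1-yl benzoate [(Z)-2-(benzoyloxymethyl)-4,5-O-isopropylidene-4,5-dihydroxyhex-2-enedial]
Conditions: (COCl)2 (3 equiv), DMSO (6 equiv), CH2Cl2, −78 °C; then iPr2NEt (8 equiv), −78 → −30 °C; cold aq. NaH2PO4 wash; used at once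
Reagents that add atoms: none
Why: Double Swern oxidation: both hydroxyls become alkoxysulfonium ions before any base is present, so no hydroxy aldehyde, lactol or acyl shift can arise, and the hindered amine at low temperature limits γ-deprotonation and Z/E isomerisation of the enal.

Step 8
Reactants: 13 Z dialdehyde
Product: 14 [(3aS,4R,5R,7aS)-4,5-dihydroxy-2,2-dimethyl-3a,4,5,7a-tetrahydro-1,3-benzodioxol-6-yl]methyl benzoate (7-O-benzoyl-3,4-O-isopropylidene cyclohexene 5,6-cis-diol)
Conditions: SmI2 (0.1 M in THF, 2.5 equiv), THF, −78 °C, slow addition of 13 (final 0.01 M), no HMPA, no proton donor; aq. NaHCO3 at −78 °C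
Reagents that add atoms: none
Why: Pinacol-type reductive cyclisation: divalent samarium transfers one electron to the conjugated C6 aldehyde (the more easily reduced carbonyl) to give a samarium-bound ketyl delocalised over C6–C1–C2, a second equivalent engages the C5 aldehyde, and the two carbonyl carbons join to form C5–C6, both oxygens staying as alkoxides on trivalent samarium until work-up. The closest known reaction type is the SmI2 pinacol cyclisation of sugar-derived 1,5- and 1,6-dialdehydes to cis-cycloalkanediols; a conjugated partner is the less common variant. The cyclohexene closes in a 6-exo-trig mode onto the C5 carbonyl; the Z alkene holds C6 next to C5, and coupling through C2, the other end of the allylic ketyl, would need a four-membered ring, so no other ring size is open. C5 and C6 are the new stereocentres, and their cis relationship is controlled by chelation of both oxygens to trivalent samarium in the bond-forming transition state. The face is controlled by C4: the trans-fused dioxolane holds O3 and O4 equatorial, the forming C5–C6 bond lies anti to C4–O4, and the bulky samarium-bound O5 should take the equatorial site trans to O4, which puts O6 pseudoaxial, where it also escapes allylic strain with the C7 arm on C1; this is the 5R,6R configuration of the target. The step needs coupling to win over two-electron (conjugate) reduction of the enal, which would open the way to elimination of O3 or of the O7 benzoate, and over intermolecular coupling; the fully substituted α-carbon and branched β-carbon of the enal disfavour β-coupling, and the absence of HMPA and proton donors, the low temperature and slow addition at high dilution are chosen to favour intramolecular ketyl coupling. A benzoate is not reduced by SmI2 in THF alone, and the cold bicarbonate quench limits benzoyl transfer from O7 to the new O6 alkoxide.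

Step 9
Reactants: 14 cis-diol; 10 benzoyl chloride
Product: 15 [(3aR,4R,5R,7aS)-4-(benzoyloxy)-5-hydroxy-2,2-dimethyl-3a,4,5,7a-tetrahydro-1,3-benzodioxol-6-yl]methyl benzoate (5,7-di-O-benzoate, O6 free)
Conditions: 2-aminoethyl diphenylborinate (Ph2BOCH2CH2NH2, 10 mol%), 10 (1.1 equiv), iPr2NEt (1.5 equiv), MeCN, 0 °C → rt
Reagents that add atoms: benzoyl chloride (10), O=C(Cl)c1ccccc1
Why: Diarylborinic-acid-catalysed regioselective acylation of a cis-1,2-diol on a six-membered ring: the catalyst binds O5 and O6 reversibly as a tetracoordinate borinate, which raises their nucleophilicity, and the acid chloride should react at the equatorial, less hindered O5 and not at the pseudoaxial allylic O6 flanked by C1 and its C7 arm; no stereocentre is formed.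

Step 10
Reactants: 15 di-O-benzoate acetonide
Product: 16 [(3S,4R,5R,6R)-5-(benzoyloxy)-3,4,6-trihydroxycyclohex-1-en-1-yl]methyl benzoate (target, CNP0198957.7)
Conditions: AcOH/H2O 4:1, 40 °C
Reagents that add atoms: none
Why: Acid-catalysed hydrolysis of the isopropylidene ketal; the trans ring fusion strains the dioxolane so that dilute acetic acid should suffice, conditions under which benzoates should neither migrate nor hydrolyse and the allylic C–O bonds should not ionise; all four stereocentres are untouched.

## Compound list

1 | (4S,5S)-2,2-dimethyl-1,3-dioxolane-4,5-dimethanol (2,3-O-isopropylidene-L-threitol) | OC[C@@H]1OC(C)(C)O[C@H]1CO | starting material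
2 | 4-methoxybenzyl chloride | COc1ccc(CCl)cc1 | starting material
3 | [(4S,5S)-5-{[(4-methoxybenzyl)oxy]methyl}-2,2-dimethyl-1,3-dioxolan-4-yl]methanol | OC[C@@H]1OC(C)(C)O[C@H]1COCc1ccc(OC)cc1 | intermediate
4 | (4R,5S)-5-{[(4-methoxybenzyl)oxy]methyl}-2,2-dimethyl-1,3-dioxolane-4-carbaldehyde | O=C[C@@H]1OC(C)(C)O[C@H]1COCc1ccc(OC)cc1 | intermediate
5 | ethyl 2-(diethoxyphosphoryl)prop-2-enoate | C=C(C(=O)OCC)P(=O)(OCC)OCC | starting material
6 | 4-methoxybenzyl alcohol | COc1ccc(CO)cc1 | starting material
7 | sodium salt of ethyl 2-(diethoxyphosphoryl)-3-[(4-methoxybenzyl)oxy]propanoate (phosphonate carbanion) | CCOC(=O)[C-](COCc1ccc(OC)cc1)P(=O)(OCC)OCC.[Na+] | intermediate (not isolated)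
8 | ethyl (2E)-2-{[(4-methoxybenzyl)oxy]methyl}-3-[(4S,5S)-5-{[(4-methoxybenzyl)oxy]methyl}-2,2-dimethyl-1,3-dioxolan-4-yl]prop-2-enoate | CCOC(=O)/C(COCc1ccc(OC)cc1)=C/[C@@H]1OC(C)(C)O[C@H]1COCc1ccc(OC)cc1 | intermediate
9 | (2Z)-2-{[(4-methoxybenzyl)oxy]methyl}-3-[(4S,5S)-5-{[(4-methoxybenzyl)oxy]methyl}-2,2-dimethyl-1,3-dioxolan-4-yl]prop-2-en-1-ol | OC/C(COCc1ccc(OC)cc1)=C/[C@@H]1OC(C)(C)O[C@H]1COCc1ccc(OC)cc1 | intermediate
10 | benzoyl chloride | O=C(Cl)c1ccccc1 | starting material
11 | (2E)-2-{[(4-methoxybenzyl)oxy]methyl}-3-[(4S,5S)-5-{[(4-methoxybenzyl)oxy]methyl}-2,2-dimethyl-1,3-dioxolan-4-yl]prop-2-en-1-yl benzoate | O=C(OC/C(COCc1ccc(OC)cc1)=C/[C@@H]1OC(C)(C)O[C@H]1COCc1ccc(OC)cc1)c1ccccc1 | intermediate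
12 | (2E)-2-(hydroxymethyl)-3-[(4S,5S)-5-(hydroxymethyl)-2,2-dimethyl-1,3-dioxolan-4-yl]prop-2-en-1-yl benzoate | O=C(OC/C(CO)=C/[C@@H]1OC(C)(C)O[C@H]1CO)c1ccccc1 | intermediate
13 | (2Z)-2-formyl-3-[(4S,5R)-5-formyl-2,2-dimethyl-1,3-dioxolan-4-yl]prop-2-en-1-yl benzoate | O=C/C(COC(=O)c1ccccc1)=C\[C@@H]1OC(C)(C)O[C@H]1C=O | intermediate (precursor of the key step)
14 | [(3aS,4R,5R,7aS)-4,5-dihydroxy-2,2-dimethyl-3a,4,5,7a-tetrahydro-1,3-benzodioxol-6-yl]methyl benzoate | O=C(OCC1=C[C@@H]2OC(C)(C)O[C@H]2[C@H](O)[C@@H]1O)c1ccccc1 | intermediate (product of the key step)
15 | [(3aR,4R,5R,7aS)-4-(benzoyloxy)-5-hydroxy-2,2-dimethyl-3a,4,5,7a-tetrahydro-1,3-benzodioxol-6-yl]methyl benzoate | O=C(OCC1=C[C@@H]2OC(C)(C)O[C@H]2[C@H](OC(=O)c2ccccc2)[C@@H]1O)c1ccccc1 | intermediate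
16 | [(3S,4R,5R,6R)-5-(benzoyloxy)-3,4,6-trihydroxycyclohex-1-en-1-yl]methyl benzoate | O=C(OCC1=C[C@H](O)[C@@H](O)[C@H](OC(=O)c2ccccc2)[C@@H]1O)c1ccccc1 | target

## Step count and least certain steps

Total step count: 10 (steps 1 to 10, one line without a separate branch). Longest linear sequence: 10 steps, from 1 to 16.

Key step (step 8). The likeliest failure is two-electron conjugate reduction of the enal outrunning the coupling, followed by elimination of O3 or of the O7 benzoate from the resulting enolate. Intermolecular coupling, facial selection at C5 against the expected sense, and benzoyl transfer from O7 to the samarium-bound O6 are lesser risks. The fallback sets out from 13 and returns at 14; it makes the C5–C6 bond as a double bond and adds the two oxygens afterwards: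
- Double Wittig methylenation of 13 (Ph3P=CH2, THF, −78 → 0 °C) would give the triene (2E)-2-ethenyl-3-[(4S,5S)-5-ethenyl-2,2-dimethyl-1,3-dioxolan-4-yl]prop-2-en-1-yl benzoate F1.
- Ring-closing metathesis of its two monosubstituted alkenes with the second-generation Grubbs catalyst (CH2Cl2, 40 °C) would give the cyclohexadiene [(3aS,7aS)-2,2-dimethyl-3a,7a-dihydro-1,3-benzodioxol-5-yl]methyl benzoate F2.
- Catalytic OsO4 with N-methylmorpholine N-oxide (acetone/H2O, 0 °C) would dihydroxylate the disubstituted, less hindered C5=C6 bond from the face opposite to O4 and arrive at 14.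

Step 3. Geometric control may be poor with this α-alkoxy aldehyde and branched phosphonate, and the oxa-Michael addition may reverse, with loss of alkoxide from 7 and oligomerisation of 5. The fallback sets out from 4 and returns at 8; it builds the trisubstituted alkene by allylic transposition instead of olefination:
- Morita–Baylis–Hillman reaction of 4 with ethyl acrylate (DABCO, rt) would give ethyl 2-{hydroxy[5-{[(4-methoxybenzyl)oxy]methyl}-2,2-dimethyl-1,3-dioxolan-4-yl]methyl}prop-2-enoate F3 as a mixture of carbinol epimers, which is of no consequence.
- N-bromosuccinimide/Me2S (CH2Cl2, 0 °C) would convert it, with allylic transposition, into ethyl (2Z)-2-(bromomethyl)-3-[(4S,5S)-5-{[(4-methoxybenzyl)oxy]methyl}-2,2-dimethyl-1,3-dioxolan-4-yl]prop-2-enoate F4, in which C3 is trans to the ester as in 8.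
- Etherification with 6 (Ag2O, CH2Cl2, rt) would return to 8.

Step 7. The amine base may cause isomerisation of the Z enal to the E enal (which cannot cyclise), or γ-deprotonation at C3 followed by elimination. The fallback sets out from 12 and returns at 13; it replaces the one-pot, base-mediated double oxidation by two base-free, chemoselective oxidations:
- MnO2 (CH2Cl2, rt) would oxidise only the allylic C6 alcohol to give the hydroxy enal (2Z)-2-formyl-3-[(4S,5S)-5-(hydroxymethyl)-2,2-dimethyl-1,3-dioxolan-4-yl]prop-2-en-1-yl benzoate F5.
- Dess–Martin periodinane (NaHCO3, CH2Cl2, 0 °C) would then oxidise O5 to give 13.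

Step 9. Discrimination between O5 and O6 may be insufficient, or over-acylation or benzoyl shifts (O7 to O6, O5 to O6) may occur under the amine base. The fallback sets out from 14 and returns at 15; it replaces selective acylation by a protecting-group relay that leaves O5 as the only free hydroxyl:
- K2CO3 in MeOH (0 °C) would remove the O7 benzoate to give the triol (3aS,4R,5R,7aS)-6-(hydroxymethyl)-2,2-dimethyl-3a,4,5,7a-tetrahydro-1,3-benzodioxole-4,5-diol F6.
- tBu2Si(OTf)2 with 2,6-lutidine (DMF, −40 °C) would bridge the 1,3-related O6 and O7 as the six-membered 6,7-O-(di-tert-butylsilanediyl) derivative F7, as 4,6-diols of pyranosides are bridged in the presence of a cis 3,4-diol.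
- Benzoylation of the one remaining hydroxyl with 10 (pyridine, DMAP) would give the 5-O-benzoyl silylene F8.
- HF·pyridine (THF, 0 °C) would free O6 and O7 to give (3aR,4R,5R,7aS)-5-hydroxy-6-(hydroxymethyl)-2,2-dimethyl-3a,4,5,7a-tetrahydro-1,3-benzodioxol-4-yl benzoate F9.
- 10 (1 equiv) with 2,4,6-collidine (CH2Cl2, −40 °C) would acylate the primary allylic O7 and return to 15.

## Further compounds

F1 | step 8 | (2E)-2-ethenyl-3-[(4S,5S)-5-ethenyl-2,2-dimethyl-1,3-dioxolan-4-yl]prop-2-en-1-yl benzoate | C=C/C(COC(=O)c1ccccc1)=C\[C@@H]1OC(C)(C)O[C@H]1C=C
F2 | step 8 | [(3aS,7aS)-2,2-dimethyl-3a,7a-dihydro-1,3-benzodioxol-5-yl]methyl benzoate | O=C(OCC1=C[C@@H]2OC(C)(C)O[C@H]2C=C1)c1ccccc1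
F3 | step 3 | ethyl 2-{hydroxy[5-{[(4-methoxybenzyl)oxy]methyl}-2,2-dimethyl-1,3-dioxolan-4-yl]methyl}prop-2-enoate (dioxolane stereocentres as in 4; both carbinol epimers) | C=C(C(=O)OCC)C(O)[C@@H]1OC(C)(C)O[C@H]1COCc1ccc(OC)cc1
F4 | step 3 | ethyl (2Z)-2-(bromomethyl)-3-[(4S,5S)-5-{[(4-methoxybenzyl)oxy]methyl}-2,2-dimethyl-1,3-dioxolan-4-yl]prop-2-enoate | CCOC(=O)/C(CBr)=C/[C@@H]1OC(C)(C)O[C@H]1COCc1ccc(OC)cc1
F5 | step 7 | (2Z)-2-formyl-3-[(4S,5S)-5-(hydroxymethyl)-2,2-dimethyl-1,3-dioxolan-4-yl]prop-2-en-1-yl benzoate | O=C/C(COC(=O)c1ccccc1)=C\[C@@H]1OC(C)(C)O[C@H]1CO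
F6 | step 9 | (3aS,4R,5R,7aS)-6-(hydroxymethyl)-2,2-dimethyl-3a,4,5,7a-tetrahydro-1,3-benzodioxole-4,5-diol | OCC1=C[C@@H]2OC(C)(C)O[C@H]2[C@H](O)[C@@H]1O
F7 | step 9 | 6,7-O-(di-tert-butylsilanediyl) derivative of F6 (O5–H free; stereocentres as in 14) | CC(C)(C)[Si]1(C(C)(C)C)OCC2=C[C@@H]3OC(C)(C)O[C@H]3[C@H](O)[C@@H]2O1
F8 | step 9 | 5-O-benzoyl derivative of F7 (stereocentres as in 14) | CC(C)(C)[Si]1(C(C)(C)C)OCC2=C[C@@H]3OC(C)(C)O[C@H]3[C@H](OC(=O)c3ccccc3)[C@@H]2O1
F9 | step 9 | (3aR,4R,5R,7aS)-5-hydroxy-6-(hydroxymethyl)-2,2-dimethyl-3a,4,5,7a-tetrahydro-1,3-benzodioxol-4-yl benzoate | OCC1=C[C@@H]2OC(C)(C)O[C@H]2[C@H](OC(=O)c2ccccc2)[C@@H]1O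
A1 | alternative 1 | 3-hydroxy-2H-pyran-2-one | O=C1OC=CC=C1O
A2 | alternative 1 | vinylene carbonate (1,3-dioxol-2-one) | O=C1OC=CO1
A3 | alternative 1 | endo cycloadduct: 2-oxabicyclo[2.2.2]oct-7-en-3-one with bridgehead hydroxyl on C1 and cis cyclic carbonate on C5/C6 (target numbering) | O[C@]1(C(=O)O2)C=C[C@@H]2[C@@H]3OC(=O)O[C@H]13
A4 | alternative 2 | methyl 3-O-benzoyl-2,4-bis-O-(tert-butyldimethylsilyl)-6-deoxy-α-D-arabino-hex-5-enopyranoside | CO[C@@H]1[C@@H](O[Si](C)(C)C(C)(C)C)[C@H](OC(=O)c2ccccc2)[C@H](O[Si](C)(C)C(C)(C)C)C(=C)O1
A5 | alternative 2 | 5-O-benzoyl-4,6-bis-O-(tert-butyldimethylsilyl)-3-hydroxycyclohexanone (target numbering; ketone C1, CH2 C2) | O=C1C[C@H](O)[C@@H](O[Si](C)(C)C(C)(C)C)[C@H](OC(=O)c2ccccc2)[C@@H]1O[Si](C)(C)C(C)(C)C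
A6 | alternative 3 | (3,3-dimethoxy-6-oxocyclohexa-1,4-dien-1-yl)methyl benzoate | O=C(OCC1=CC(OC)(OC)C=CC1=O)c1ccccc1
A7 | alternative 3 | 4,5-epoxide of A6 (ketone C6, ketal C3; target numbering) | O=C(OCC1=CC(OC)(OC)[C@H]2O[C@H]2C1=O)c1ccccc1
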